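**Strategy.** Everything rests on closing the dimethylpyran ring (ring D) last, on the complete isoflavone, by forming the bond between the pyran alkene carbon C4 and the ring-B carbon C5' (C4a of the chromene). A gold-catalysed 6-endo-dig hydroarylation of a 4'-O-(1,1-dimethylpropargyl) ether does this in one isomerisation. It exploits the resorcinol pattern of ring B: C5' is ortho to the ether oxygen, para to the free 2'-hydroxyl and unhindered, while C3' sits between two oxygens. The precursor is an isomer of the MOM-protected target, assembled by Suzuki coupling of a ring-A 3-iodochromone (from 2',6'-dihydroxyacetophenone) with a resorcinol borate, hydrogenolysis and selective 4'-O-propargylation.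

Key step: step 10

Remark on locants: chromone positions are unprimed (ring A = C5 to C8, ring C = pyranone), ring B is primed, ring D is the dimethylpyran; acetophenone intermediates are numbered from the acetyl-bearing carbon C1.

**Step 1**
Reactants: 1 2',6'-dihydroxyacetophenone
Product: 3 1-(2,3,6-trihydroxyphenyl)ethanone, via aryl sulfate 2 (not isolated)
Conditions: K2S2O8, 10% aq NaOH, 0 °C to rt; then HCl, 90 °C
Reagents that add atoms: potassium peroxodisulfate, [K+].[K+].[O-]S(=O)(=O)OOS(=O)(=O)[O-]
Why: Elbs persulfate oxidation: the phenolate is sulfated at the carbon para to one phenoxide oxygen (the two such carbons are equivalent by symmetry), and acid hydrolysis of the aryl sulfate should free the new hydroxyl.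

**Step 2**
Reactants: 3 1-(2,3,6-trihydroxyphenyl)ethanone
Product: 4 1-[2-hydroxy-3,6-bis(methoxymethoxy)phenyl]ethanone
Conditions: MOMCl (2.1 equiv), iPr2NEt, CH2Cl2, 0 °C to rt, under argon
Reagents that add atoms: chloromethyl methyl ether, COCCl
Why: MOM acetal formation (Williamson type): the non-chelated 3-hydroxyl and the less hindered 6-hydroxyl should react, whereas the 2-hydroxyl, flanked by the acetyl group and the new 3-OMOM group and hydrogen-bonded to the carbonyl, should stay free, which fixes the oxygen that later becomes the pyranone oxygen.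

**Step 3**
Reactants: 4 1-[2-hydroxy-3,6-bis(methoxymethoxy)phenyl]ethanone
Product: 5 1-[3-bromo-6-hydroxy-2,5-bis(methoxymethoxy)phenyl]ethanone
Conditions: NBS, MeCN, 0 °C
Reagents that add atoms: N-bromosuccinimide, O=C1CCC(=O)N1Br
Why: Electrophilic aromatic bromination: C5 of 4 is para to the free hydroxyl, ortho to an acetal oxygen and meta to the acetyl group, whereas C4 is para to the acetyl group, so bromine should enter at C5.

**Step 4**
Reactants: 5 1-[3-bromo-6-hydroxy-2,5-bis(methoxymethoxy)phenyl]ethanone; 6 2-methylbut-3-en-2-ol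
Product: 8 1-[2-hydroxy-5-(3-hydroxy-3-methylbutyl)-3,6-bis(methoxymethoxy)phenyl]ethanone, via alkylborane 7 (not isolated)
Conditions: 6, 9-BBN, THF, 0 °C to rt; then 5, Pd(OAc)2, SPhos, K3PO4, THF/H2O, 65 °C
Reagents that add atoms: none
Why: Anti-Markovnikov hydroboration of the terminal alkene followed by B-alkyl Suzuki–Miyaura coupling should join the primary alkylborane to the aryl bromide; ketone, phenol, acetals and tertiary alcohol tolerate the phosphate base.

**Step 5**
Reactants: 8 1-[2-hydroxy-5-(3-hydroxy-3-methylbutyl)-3,6-bis(methoxymethoxy)phenyl]ethanone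
Product: 10 6-(3-hydroxy-3-methylbutyl)-3-iodo-5,8-bis(methoxymethoxy)-4H-chromen-4-one, via enaminone 9 (not isolated)
Conditions: Me2NCH(OMe)2, 95 °C; concentrate; then I2, pyridine, CHCl3, rt
Reagents that add atoms: N,N-dimethylformamide dimethyl acetal, COC(OC)N(C)C; iodine, II
Why: Enaminone formation at the acetyl methyl group and iodine-induced cyclisation (3-iodochromone synthesis from 2-hydroxyaryl enaminones): only the free 2-hydroxyl can add to the iminium carbon and expel dimethylamine, and pyridine buffers the acid so the MOM acetals survive.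

**Step 6**
Reactants: 11 4-bromobenzene-1,3-diol (4-bromoresorcinol)
Product: 12 2,4-bis(benzyloxy)-1-bromobenzene
Conditions: BnBr, K2CO3, DMF, 60 °C
Reagents that add atoms: benzyl bromide, BrCc1ccccc1
Why: Williamson ether synthesis on both phenols; no selectivity is needed.

**Step 7**
Reactants: 12 2,4-bis(benzyloxy)-1-bromobenzene; 10 6-(3-hydroxy-3-methylbutyl)-3-iodo-5,8-bis(methoxymethoxy)-4H-chromen-4-one
Product: 15 3-[2,4-bis(benzyloxy)phenyl]-6-(3-hydroxy-3-methylbutyl)-5,8-bis(methoxymethoxy)-4H-chromen-4-one, via aryllithium 13 (not isolated), via lithium arylborate 14 (not isolated)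
Conditions: 12, n-BuLi, THF, −78 °C; B(OiPr)3, −78 °C to rt; then 10, Pd(dppf)Cl2, aq K3PO4, THF, 60 °C
Reagents that add atoms: none
Why: Bromine–lithium exchange, trapping as the triisopropyl borate and Suzuki–Miyaura coupling with the iodide at C3 of the chromone (standard isoflavone assembly); the iodide with its free tertiary alcohol is added only after the aryllithium has been consumed.

**Step 8**
Reactants: 15 3-[2,4-bis(benzyloxy)phenyl]-6-(3-hydroxy-3-methylbutyl)-5,8-bis(methoxymethoxy)-4H-chromen-4-one
Product: 16 3-(2,4-dihydroxyphenyl)-6-(3-hydroxy-3-methylbutyl)-5,8-bis(methoxymethoxy)-4H-chromen-4-one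
Conditions: H2 (1 atm), 10% Pd/C, EtOAc/MeOH, rt, stopped at full debenzylation
Reagents that add atoms: none
Why: Hydrogenolysis of the two benzyl ethers; MOM acetals and the tertiary alcohol are inert, and the pyranone double bond is reduced much more slowly.

**Step 9**
Reactants: 16 3-(2,4-dihydroxyphenyl)-6-(3-hydroxy-3-methylbutyl)-5,8-bis(methoxymethoxy)-4H-chromen-4-one; 17 3-chloro-3-methylbut-1-yne
Product: 18 3-{2-hydroxy-4-[(2-methylbut-3-yn-2-yl)oxy]phenyl}-6-(3-hydroxy-3-methylbutyl)-5,8-bis(methoxymethoxy)-4H-chromen-4-one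
Conditions: 17 (1.2 equiv), DBU, CuCl2·2H2O (1 mol%), MeCN, 0 °C
Reagents that add atoms: none
Why: CuCl2-catalysed propargylic substitution of the tertiary chloride by a phenoxide: the 4'-hydroxyl is unhindered, whereas the 2'-hydroxyl is hydrogen-bonded to the C4 carbonyl and flanked by ring C, and the tertiary alcohol is not acidic enough to react.

**Step 10**
Reactants: 18 3-{2-hydroxy-4-[(2-methylbut-3-yn-2-yl)oxy]phenyl}-6-(3-hydroxy-3-methylbutyl)-5,8-bis(methoxymethoxy)-4H-chromen-4-one
Product: 19 6-(3-hydroxy-3-methylbutyl)-3-(7-hydroxy-2,2-dimethyl-2H-chromen-6-yl)-5,8-bis(methoxymethoxy)-4H-chromen-4-one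
Conditions: Ph3PAuNTf2 (3 mol%), CH2Cl2, rt
Reagents that add atoms: none
Why: Cationic monovalent gold coordinates the terminal alkyne and ring-B carbon C5' attacks the alkyne terminus anti to the metal, giving an arenium ion that rearomatises and a vinylgold species that is protodeaurated to the 2H-chromene. The closest known reaction type is the gold-catalysed intramolecular hydroarylation of aryl 1,1-dimethylpropargyl ethers to 2,2-dimethyl-2H-chromenes. Ring D closes in the 6-endo-dig mode, the normal one for terminal aryl propargyl ethers and helped here by the gem-dimethyl group; no stereocentre is formed. The step needs site selectivity between C5' and C3', both ortho to the ether oxygen: C5' is para to the free 2'-hydroxyl and has a hydrogen neighbour, whereas C3' is flanked by two oxygen substituents, so attack at C5' should dominate. The pyranone alkene is electron-poor, the only free ring-A position (C7) is out of reach, and the non-acidic catalyst should leave the MOM acetals and the tertiary alcohol untouched.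

**Step 11**
Reactants: 19 6-(3-hydroxy-3-methylbutyl)-3-(7-hydroxy-2,2-dimethyl-2H-chromen-6-yl)-5,8-bis(methoxymethoxy)-4H-chromen-4-one
Product: 20 target
Conditions: ZnBr2, n-PrSH, CH2Cl2, 0 °C to rt, under argon
Reagents that add atoms: none
Why: Lewis acid–thiol cleavage of the two aryl MOM acetals (the methoxymethyl group is transferred to sulfur) under non-protic conditions, chosen to avoid acid-induced cyclisation of the tertiary alcohol onto the 5-hydroxyl and hydration of the chromene.

**Compound list**

1 | 2',6'-dihydroxyacetophenone | CC(=O)c1c(O)cccc1O | starting material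
2 | potassium 3-acetyl-2,4-dihydroxyphenyl sulfate | CC(=O)c1c(O)ccc(OS(=O)(=O)[O-])c1O.[K+] | intermediate
3 | 1-(2,3,6-trihydroxyphenyl)ethanone | CC(=O)c1c(O)ccc(O)c1O | intermediate
4 | 1-[2-hydroxy-3,6-bis(methoxymethoxy)phenyl]ethanone | CC(=O)c1c(OCOC)ccc(OCOC)c1O | intermediate
5 | 1-[3-bromo-6-hydroxy-2,5-bis(methoxymethoxy)phenyl]ethanone | CC(=O)c1c(OCOC)c(Br)cc(OCOC)c1O | intermediate
6 | 2-methylbut-3-en-2-ol | CC(C)(O)C=C | starting material
7 | 4-(9-borabicyclo[3.3.1]nonan-9-yl)-2-methylbutan-2-ol | CC(C)(O)CCB1C2CCCC1CCC2 | intermediate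
8 | 1-[2-hydroxy-5-(3-hydroxy-3-methylbutyl)-3,6-bis(methoxymethoxy)phenyl]ethanone | CC(=O)c1c(OCOC)c(CCC(C)(C)O)cc(OCOC)c1O | intermediate
9 | (E)-3-(dimethylamino)-1-[2-hydroxy-5-(3-hydroxy-3-methylbutyl)-3,6-bis(methoxymethoxy)phenyl]prop-2-en-1-one | CN(C)/C=C/C(=O)c1c(OCOC)c(CCC(C)(C)O)cc(OCOC)c1O | intermediate
10 | 6-(3-hydroxy-3-methylbutyl)-3-iodo-5,8-bis(methoxymethoxy)-4H-chromen-4-one | CC(C)(O)CCc1cc(OCOC)c2occ(I)c(=O)c2c1OCOC | intermediate
11 | 4-bromobenzene-1,3-diol | Oc1ccc(Br)c(O)c1 | starting material
12 | 2,4-bis(benzyloxy)-1-bromobenzene | Brc1ccc(OCc2ccccc2)cc1OCc1ccccc1 | intermediate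
13 | [2,4-bis(benzyloxy)phenyl]lithium | [Li]c1ccc(OCc2ccccc2)cc1OCc1ccccc1 | intermediate
14 | lithium [2,4-bis(benzyloxy)phenyl]tri(propan-2-yloxy)borate | [Li+].CC(C)O[B-](OC(C)C)(OC(C)C)c1ccc(OCc2ccccc2)cc1OCc1ccccc1 | intermediate
15 | 3-[2,4-bis(benzyloxy)phenyl]-6-(3-hydroxy-3-methylbutyl)-5,8-bis(methoxymethoxy)-4H-chromen-4-one | CC(C)(O)CCc1cc(OCOC)c2occ(-c3ccc(OCc4ccccc4)cc3OCc3ccccc3)c(=O)c2c1OCOC | intermediate
16 | 3-(2,4-dihydroxyphenyl)-6-(3-hydroxy-3-methylbutyl)-5,8-bis(methoxymethoxy)-4H-chromen-4-one | CC(C)(O)CCc1cc(OCOC)c2occ(-c3ccc(O)cc3O)c(=O)c2c1OCOC | intermediate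
17 | 3-chloro-3-methylbut-1-yne | CC(C)(Cl)C#C | starting material
18 | 3-{2-hydroxy-4-[(2-methylbut-3-yn-2-yl)oxy]phenyl}-6-(3-hydroxy-3-methylbutyl)-5,8-bis(methoxymethoxy)-4H-chromen-4-one | CC(C)(O)CCc1cc(OCOC)c2occ(-c3ccc(OC(C)(C)C#C)cc3O)c(=O)c2c1OCOC | intermediate
19 | 6-(3-hydroxy-3-methylbutyl)-3-(7-hydroxy-2,2-dimethyl-2H-chromen-6-yl)-5,8-bis(methoxymethoxy)-4H-chromen-4-one | CC(C)(O)CCc1cc(OCOC)c2occ(-c3cc4c(cc3O)OC(C)(C)C=C4)c(=O)c2c1OCOC | intermediate
20 | 5,8-dihydroxy-6-(3-hydroxy-3-methylbutyl)-3-(7-hydroxy-2,2-dimethyl-2H-chromen-6-yl)-4H-chromen-4-one | CC(C)(O)CCc1cc(O)c2occ(-c3cc4c(cc3O)OC(C)(C)C=C4)c(=O)c2c1O | target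

Total step count: 11. Longest linear sequence: 10 steps (steps 1 to 5, then 7 to 11).

**Steps most likely to fail**

Step 10 (key step). The cationic gold catalyst may ionise the tertiary propargylic carbon–oxygen bond, so that the ether is lost and phenol 16 returns, or closure at C3' may compete. The fallback sets out from 18 and comes back at 19. It abandons metal catalysis for the thermal aromatic propargyl Claisen cascade (N,N-diethylaniline, 190 °C). A [3,3] shift makes the same bond to C5'; enolisation, a 1,5-hydrogen shift and an oxa-6π electrocyclisation then close ring D. The electron-donating meta-hydroxyl directs the shift to the para carbon C5'. No new compound is isolated.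

Step 2. Regiocontrol may be lost: the 2-hydroxyl may be alkylated in place of the 6-hydroxyl, or all three hydroxyls may react. The fallback sets out from 3 and comes back at 4, masking the catechol pair first. PhB(OH)2 in toluene with azeotropic removal of water should give the cyclic boronate 1-(5-hydroxy-2-phenyl-1,3,2-benzodioxaborol-4-yl)ethanone F1. MOMCl and iPr2NEt at 40 °C then protect the only remaining hydroxyl to give 1-[5-(methoxymethoxy)-2-phenyl-1,3,2-benzodioxaborol-4-yl]ethanone F2. Aqueous work-up hydrolyses the boronate to 1-[2,3-dihydroxy-6-(methoxymethoxy)phenyl]ethanone F3. One equivalent of MOMCl with iPr2NEt at 0 °C should then react only at the non-chelated 3-hydroxyl and give 4.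

Step 1. Conversion may be low and the electron-rich product may be oxidised further by persulfate. The fallback sets out from 1 and comes back at 3. Teuber oxidation with (KSO3)2NO in phosphate-buffered aqueous acetone should give 2-acetyl-3-hydroxycyclohexa-2,5-diene-1,4-dione F4, which Na2S2O4 in water/EtOAc reduces to 3.

**Further compounds**
F0 | step 10 | none | none
F1 | step 2 | 1-(5-hydroxy-2-phenyl-1,3,2-benzodioxaborol-4-yl)ethanone | CC(=O)c1c(O)ccc2OB(c3ccccc3)Oc12
F2 | step 2 | 1-[5-(methoxymethoxy)-2-phenyl-1,3,2-benzodioxaborol-4-yl]ethanone | CC(=O)c1c(OCOC)ccc2OB(c3ccccc3)Oc12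
F3 | step 2 | 1-[2,3-dihydroxy-6-(methoxymethoxy)phenyl]ethanone | CC(=O)c1c(OCOC)ccc(O)c1O
F4 | step 1 | 2-acetyl-3-hydroxycyclohexa-2,5-diene-1,4-dione | CC(=O)C1=C(O)C(=O)C=CC1=O
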